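**Retrosynthetic overview**

- Ring B of this 5,7-dihydroxyisoflavone carries four contiguous groups, C2'-OH, C3'-(3-hydroxy-3-methylbutyl), C4'-OH and C5'-OMe, with the C2' and C5' oxygens para. This hydroquinone monomethyl ether maps atom for atom onto a squarate-derived 2-alkyl-3-benzyloxy-4-methoxy-4-alkenylcyclobutenone.
- Ring B is made first, by thermal ring expansion of cyclobutenone 15 (C1'–C2' bond). Cyclobutenone 15 is assembled on dibenzyl squarate by two successive organolithium additions, and the alkenyl partner delivers a two-carbon arm at C1'.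
- The arm becomes an arylacetic Weinreb amide that acylates lithiated tris-MOM phloroglucinol (ring A brought in intact, C4–C4a bond). A DMF acetal supplies C2 and acid closes the pyranone ring C (O1–C2 bond).
- The tertiary carbinol flanked by two phenols would cyclise to a chroman under strong acid, so both ring-B phenols stay benzylated until a final neutral hydrogenolysis.

Key step: step 8

Remark: the target has no stereocentre; the stereocentres of 7, 14, 15, 17 and 28 are racemic and vanish later, so only the (E) geometry of the alkenyl unit (12, 13) has to be set.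

**Route**

Step 1
Reactants: 1 4-bromo-2-methylbutan-2-ol
Product: 2 tert-butyl[(4-bromo-2-methylbutan-2-yl)oxy]dimethylsilane
Conditions: TBSOTf, 2,6-lutidine, CH2Cl2, 0 °C → rt
Reagents that add atoms: tert-butyldimethylsilyl triflate, CC(C)(C)[Si](C)(C)OS(=O)(=O)C(F)(F)F
Why: O-silylation of the hindered tertiary alcohol with a silyl triflate and a non-nucleophilic base (silyl ether formation) leaves the primary bromide untouched.

Step 2
Reactants: 2 tert-butyl[(4-bromo-2-methylbutan-2-yl)oxy]dimethylsilane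
Product: 3 tert-butyl[(4-iodo-2-methylbutan-2-yl)oxy]dimethylsilane
Conditions: NaI, acetone, reflux
Reagents that add atoms: sodium iodide, [Na+].[I-]
Why: Finkelstein halide exchange (SN2 at the unhindered primary carbon, driven by precipitation of NaBr) should give the iodide that undergoes clean lithium–iodine exchange.

Step 3
Reactants: 4 squaric acid
Product: 5 dibenzyl squarate (3,4-bis(benzyloxy)cyclobut-3-ene-1,2-dione)
Conditions: BnOH (excess), toluene, reflux, Dean–Stark
Reagents that add atoms: benzyl alcohol, OCc1ccccc1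
Why: Self-catalysed azeotropic esterification of the strongly acidic vinylogous diacid (Fischer-type esterification) should give the diester, as it does with other alcohols.

Step 4
Reactants: 3 tert-butyl[(4-iodo-2-methylbutan-2-yl)oxy]dimethylsilane; 5 dibenzyl squarate
Product: 8 3-benzyloxy-4-[3-(tert-butyldimethylsilyloxy)-3-methylbutyl]cyclobut-3-ene-1,2-dione, via the side-chain alkyllithium 6 (not isolated), via the lithium alkoxide adduct 7 (not isolated)
Conditions: 3, t-BuLi (2.1 equiv), Et2O/pentane, −78 °C; add to 5, THF, −78 °C; TFAA, −78 °C; aq. NH4Cl, → rt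
Reagents that add atoms: water, O
Why: Lithium–iodine exchange gives the primary alkyllithium, which adds 1,2 to one carbonyl of the symmetric squarate; trifluoroacetylation of the carbinol and hydrolysis on work-up then effect the known squarate-adduct to 3-alkoxy-4-alkylcyclobutenedione rearrangement with loss of one benzyloxy group.

Step 5
Reactants: 9 but-3-yn-1-ol
Product: 10 (but-3-yn-1-yloxy)(tert-butyl)dimethylsilane
Conditions: TBSCl, imidazole, CH2Cl2, rt
Reagents that add atoms: tert-butyldimethylsilyl chloride, CC(C)(C)[Si](C)(C)Cl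
Why: Standard silyl ether formation on a primary alcohol gives a group that tolerates the organometallic steps and can later be removed selectively beside the tertiary silyl ether.

Step 6
Reactants: 10 (but-3-yn-1-yloxy)(tert-butyl)dimethylsilane
Product: 12 (E)-tert-butyl[(4-iodobut-3-en-1-yl)oxy]dimethylsilane, via the (E)-alkenylzirconocene chloride 11 (not isolated)
Conditions: Cp2Zr(H)Cl, THF, rt; then I2, 0 °C
Reagents that add atoms: iodine, II
Why: syn-Hydrozirconation of the terminal alkyne places zirconium at the terminal carbon and iodinolysis of the C–Zr bond with retention gives the (E)-iodoalkene (hydrozirconation–iodination).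

Step 7
Reactants: 12 (E)-tert-butyl[(4-iodobut-3-en-1-yl)oxy]dimethylsilane; 8 3-benzyloxy-4-[3-(tert-butyldimethylsilyloxy)-3-methylbutyl]cyclobut-3-ene-1,2-dione
Product: 15 (±)-3-benzyloxy-4-[(E)-4-(tert-butyldimethylsilyloxy)but-1-enyl]-4-methoxy-2-[3-(tert-butyldimethylsilyloxy)-3-methylbutyl]cyclobut-2-enone, via the (E)-alkenyllithium 13 (not isolated), via the lithium alkoxide 14 (not isolated)
Conditions: 12, t-BuLi (2.0 equiv), Et2O, −78 °C; add 8, THF, −78 °C; MeOTf, −78 → 0 °C
Reagents that add atoms: methyl triflate, COS(=O)(=O)C(F)(F)F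
Why: Lithium–iodine exchange retains the (E) geometry, the alkenyllithium adds 1,2 to the more electrophilic carbonyl (the one next to the benzyloxy-bearing carbon, not the vinylogous ester carbonyl), and the alkoxide is O-methylated in situ (Williamson-type alkylation); the new stereocentre is uncontrolled and is destroyed in step 8.

Step 8
Reactants: 15 (±)-3-benzyloxy-4-[(E)-4-(tert-butyldimethylsilyloxy)but-1-enyl]-4-methoxy-2-[3-(tert-butyldimethylsilyloxy)-3-methylbutyl]cyclobut-2-enone
Product: 18 3-benzyloxy-6-[2-(tert-butyldimethylsilyloxy)ethyl]-4-methoxy-2-[3-(tert-butyldimethylsilyloxy)-3-methylbutyl]phenol, via the dienylketene 16 (not isolated), via the cyclohexa-2,4-dienone 17 (not isolated)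
Conditions: toluene (degassed, 0.02 M), 110 °C
Reagents that add atoms: none
Why: Heating opens the cyclobutenone by conrotatory 4π-electrocyclic cleavage of the C1–C4 bond to dienylketene 16; the methoxy donor on C4 turns outward, so the butenyl group turns inward and lies cis to the ketene. The ketene carbon and the alkene terminus then join in a 6π-electrocyclisation, the only ring closure of the step, which forms carbocyclic ring B through the C1'–C2' bond and gives dienone 17; enolisation delivers phenol 18. This is the Moore ring expansion of 4-alkenyl-4-alkoxycyclobutenones to 4-alkoxyphenols, applied here to a new substrate. No stereocentre is created, since the racemic C4 centre of 15 and the sp3 centre of 17 both become aromatic carbons. The step needs torquoselective outward rotation of the methoxy group, which the oxygen lone pair on C4 secures, and the substitution pattern is fixed beforehand: the ketene carbon becomes C2'-OH, the alkyl- and benzyloxy-bearing carbons become C3' and C4', and the methoxy carbon becomes C5'.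

Step 9
Reactants: 18 3-benzyloxy-6-[2-(tert-butyldimethylsilyloxy)ethyl]-4-methoxy-2-[3-(tert-butyldimethylsilyloxy)-3-methylbutyl]phenol
Product: 19 2,4-bis(benzyloxy)-1-[2-(tert-butyldimethylsilyloxy)ethyl]-5-methoxy-3-[3-(tert-butyldimethylsilyloxy)-3-methylbutyl]benzene
Conditions: BnBr, K2CO3, Bu4NI (cat.), DMF, 50 °C
Reagents that add atoms: benzyl bromide, BrCc1ccccc1
Why: Williamson etherification of the hindered phenoxide caps the C2' oxygen, which would otherwise allow quinone formation on oxidation and benzofuran formation at the deoxybenzoin stage.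

Step 10
Reactants: 19 2,4-bis(benzyloxy)-1-[2-(tert-butyldimethylsilyloxy)ethyl]-5-methoxy-3-[3-(tert-butyldimethylsilyloxy)-3-methylbutyl]benzene
Product: 20 2-{2,4-bis(benzyloxy)-5-methoxy-3-[3-(tert-butyldimethylsilyloxy)-3-methylbutyl]phenyl}ethanol
Conditions: CSA (cat.), MeOH/CH2Cl2 (1:1), 0 °C
Reagents that add atoms: none
Why: Acid-catalysed methanolysis of silyl ethers is far faster at the unhindered primary site than at the tertiary one, so the arm should be unmasked selectively without any oxidant touching the electron-rich ring B.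

Step 11
Reactants: 20 2-{2,4-bis(benzyloxy)-5-methoxy-3-[3-(tert-butyldimethylsilyloxy)-3-methylbutyl]phenyl}ethanol
Product: 22 {2,4-bis(benzyloxy)-5-methoxy-3-[3-(tert-butyldimethylsilyloxy)-3-methylbutyl]phenyl}acetic acid, via the arylacetaldehyde 21 (not isolated)
Conditions: TEMPO (cat.), PhI(OAc)2 (2.2 equiv), MeCN/H2O (1:1), rt
Reagents that add atoms: water, O
Why: Oxoammonium-mediated oxidation (TEMPO/PhI(OAc)2) takes the primary alcohol through the aldehyde hydrate to the acid under nearly neutral, chlorine-free conditions that spare the silyl and benzyl ethers.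

Step 12
Reactants: 22 {2,4-bis(benzyloxy)-5-methoxy-3-[3-(tert-butyldimethylsilyloxy)-3-methylbutyl]phenyl}acetic acid
Product: 24 2-{2,4-bis(benzyloxy)-5-methoxy-3-[3-(tert-butyldimethylsilyloxy)-3-methylbutyl]phenyl}-N-methoxy-N-methylacetamide, via the acyl imidazole 23 (not isolated)
Conditions: CDI, THF, rt; then MeNH(OMe)·HCl, rt
Reagents that add atoms: N,O-dimethylhydroxylamine hydrochloride, CNOC.Cl
Why: Amide coupling through the acyl imidazole gives the Weinreb amide without acid or strong base.

Step 13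
Reactants: 25 phloroglucinol
Product: 26 1,3,5-tris(methoxymethoxy)benzene
Conditions: MOMCl, iPr2NEt, CH2Cl2/DMF, 0 °C → rt
Reagents that add atoms: chloromethyl methyl ether, COCCl
Why: O-Alkylation of the three phenols with the hard chloromethyl ether (acetal protection) gives a symmetric arene in which every ring position lies between two directing groups.

Step 14
Reactants: 26 1,3,5-tris(methoxymethoxy)benzene; 24 2-{2,4-bis(benzyloxy)-5-methoxy-3-[3-(tert-butyldimethylsilyloxy)-3-methylbutyl]phenyl}-N-methoxy-N-methylacetamide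
Product: 29 2-{2,4-bis(benzyloxy)-5-methoxy-3-[3-(tert-butyldimethylsilyloxy)-3-methylbutyl]phenyl}-1-[2,4,6-tris(methoxymethoxy)phenyl]ethanone, via the aryllithium 27 (not isolated), via the chelated tetrahedral adduct 28 (not isolated)
Conditions: 26 (2 equiv), n-BuLi, TMEDA, THF, 0 °C; then 24, −78 → 0 °C; aq. NH4Cl
Reagents that add atoms: none
Why: Directed ortho-metalation between two OMOM groups gives a single aryllithium, and its addition to the Weinreb amide stops at the chelated tetrahedral adduct, which releases the deoxybenzoin only on work-up (Weinreb ketone synthesis).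

Step 15
Reactants: 29 2-{2,4-bis(benzyloxy)-5-methoxy-3-[3-(tert-butyldimethylsilyloxy)-3-methylbutyl]phenyl}-1-[2,4,6-tris(methoxymethoxy)phenyl]ethanone
Product: 30 (E)-2-{2,4-bis(benzyloxy)-5-methoxy-3-[3-(tert-butyldimethylsilyloxy)-3-methylbutyl]phenyl}-3-(dimethylamino)-1-[2,4,6-tris(methoxymethoxy)phenyl]prop-2-en-1-one
Conditions: Me2NCH(OMe)2, toluene, 95 °C
Reagents that add atoms: N,N-dimethylformamide dimethyl acetal, COC(OC)N(C)C
Why: Condensation of the doubly activated methylene with the amide acetal (enaminone formation) installs the future C2 under neutral conditions; the alkene geometry is of no consequence.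

Step 16
Reactants: 30 (E)-2-{2,4-bis(benzyloxy)-5-methoxy-3-[3-(tert-butyldimethylsilyloxy)-3-methylbutyl]phenyl}-3-(dimethylamino)-1-[2,4,6-tris(methoxymethoxy)phenyl]prop-2-en-1-one
Product: 32 2',4'-bis(benzyloxy)-5,7-dihydroxy-3'-(3-hydroxy-3-methylbutyl)-5'-methoxyisoflavone, via the silyl-protected isoflavone 31 (not isolated)
Conditions: 2 M HCl, MeOH/THF, 40 °C; concentrate; HF·pyridine, pyridine/THF, 0 °C → rt
Reagents that add atoms: none
Why: Acid cleaves the three aryl MOM acetals and the freed ortho phenol closes ring C by 6-endo conjugate addition to the enaminone with loss of dimethylamine (chromone synthesis from an enaminone), then buffered fluoride removes whatever tertiary silyl ether remains; the benzyl ethers on C2' and C4' prevent the carbinol from closing a chroman.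

Step 17
Reactants: 32 2',4'-bis(benzyloxy)-5,7-dihydroxy-3'-(3-hydroxy-3-methylbutyl)-5'-methoxyisoflavone
Product: 33 2',4',5,7-tetrahydroxy-3'-(3-hydroxy-3-methylbutyl)-5'-methoxyisoflavone (CNP0277410.0)
Conditions: H2 (1 atm), 10% Pd/C, EtOAc/MeOH, rt, stop at full debenzylation
Reagents that add atoms: none
Why: Catalytic hydrogenolysis of the two aryl benzyl ethers frees the last phenols under neutral conditions, under which the tertiary alcohol does not cyclise and the chromone double bond is not expected to be reduced.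

**Compound list**

1 | 4-bromo-2-methylbutan-2-ol | CC(C)(O)CCBr | starting material
2 | tert-butyl[(4-bromo-2-methylbutan-2-yl)oxy]dimethylsilane | CC(C)(CCBr)O[Si](C)(C)C(C)(C)C | intermediate
3 | tert-butyl[(4-iodo-2-methylbutan-2-yl)oxy]dimethylsilane | CC(C)(CCI)O[Si](C)(C)C(C)(C)C | intermediate
4 | squaric acid | OC1=C(O)C(=O)C1=O | starting material
5 | dibenzyl squarate | O=C1C(=O)C(OCc2ccccc2)=C1OCc1ccccc1 | intermediate
6 | [3-(tert-butyldimethylsilyloxy)-3-methylbutyl]lithium | [Li]CCC(C)(C)O[Si](C)(C)C(C)(C)C | intermediate (not isolated)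
7 | lithium alkoxide of (±)-2,3-bis(benzyloxy)-4-hydroxy-4-[3-(tert-butyldimethylsilyloxy)-3-methylbutyl]cyclobut-2-enone | [Li]OC1(CCC(C)(C)O[Si](C)(C)C(C)(C)C)C(=O)C(OCc2ccccc2)=C1OCc1ccccc1 | intermediate (not isolated)
8 | 3-benzyloxy-4-[3-(tert-butyldimethylsilyloxy)-3-methylbutyl]cyclobut-3-ene-1,2-dione | O=C1C(=O)C(OCc2ccccc2)=C1CCC(C)(C)O[Si](C)(C)C(C)(C)C | intermediate
9 | but-3-yn-1-ol | C#CCCO | starting material
10 | (but-3-yn-1-yloxy)(tert-butyl)dimethylsilane | C#CCCO[Si](C)(C)C(C)(C)C | intermediate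
11 | chlorobis(cyclopentadienyl)[(E)-4-(tert-butyldimethylsilyloxy)but-1-enyl]zirconium | Cl[Zr](/C=C/CCO[Si](C)(C)C(C)(C)C)(C1C=CC=C1)C1C=CC=C1 | intermediate (not isolated)
12 | (E)-tert-butyl[(4-iodobut-3-en-1-yl)oxy]dimethylsilane | I/C=C/CCO[Si](C)(C)C(C)(C)C | intermediate
13 | (E)-[4-(tert-butyldimethylsilyloxy)but-1-enyl]lithium | [Li]/C=C/CCO[Si](C)(C)C(C)(C)C | intermediate (not isolated)
14 | lithium alkoxide of (±)-3-benzyloxy-4-[(E)-4-(tert-butyldimethylsilyloxy)but-1-enyl]-4-hydroxy-2-[3-(tert-butyldimethylsilyloxy)-3-methylbutyl]cyclobut-2-enone | [Li]OC1(/C=C/CCO[Si](C)(C)C(C)(C)C)C(=O)C(CCC(C)(C)O[Si](C)(C)C(C)(C)C)=C1OCc1ccccc1 | intermediate (not isolated)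
15 | (±)-3-benzyloxy-4-[(E)-4-(tert-butyldimethylsilyloxy)but-1-enyl]-4-methoxy-2-[3-(tert-butyldimethylsilyloxy)-3-methylbutyl]cyclobut-2-enone | COC1(/C=C/CCO[Si](C)(C)C(C)(C)C)C(=O)C(CCC(C)(C)O[Si](C)(C)C(C)(C)C)=C1OCc1ccccc1 | intermediate (key-step precursor)
16 | (3Z,5E)-3-benzyloxy-4-methoxy-8-(tert-butyldimethylsilyloxy)-2-[3-(tert-butyldimethylsilyloxy)-3-methylbutyl]octa-1,3,5-trien-1-one (dienylketene) | O=C=C(CCC(C)(C)O[Si](C)(C)C(C)(C)C)/C(OCc1ccccc1)=C(OC)\C=C\CCO[Si](C)(C)C(C)(C)C | intermediate (not isolated)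
17 | (±)-3-benzyloxy-6-[2-(tert-butyldimethylsilyloxy)ethyl]-4-methoxy-2-[3-(tert-butyldimethylsilyloxy)-3-methylbutyl]cyclohexa-2,4-dienone | O=C1C(CCC(C)(C)O[Si](C)(C)C(C)(C)C)=C(OCc2ccccc2)C(OC)=CC1CCO[Si](C)(C)C(C)(C)C | intermediate (not isolated)
18 | 3-benzyloxy-6-[2-(tert-butyldimethylsilyloxy)ethyl]-4-methoxy-2-[3-(tert-butyldimethylsilyloxy)-3-methylbutyl]phenol | COc1cc(CCO[Si](C)(C)C(C)(C)C)c(O)c(CCC(C)(C)O[Si](C)(C)C(C)(C)C)c1OCc1ccccc1 | intermediate (key-step product)
19 | 2,4-bis(benzyloxy)-1-[2-(tert-butyldimethylsilyloxy)ethyl]-5-methoxy-3-[3-(tert-butyldimethylsilyloxy)-3-methylbutyl]benzene | COc1cc(CCO[Si](C)(C)C(C)(C)C)c(OCc2ccccc2)c(CCC(C)(C)O[Si](C)(C)C(C)(C)C)c1OCc1ccccc1 | intermediate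
20 | 2-{2,4-bis(benzyloxy)-5-methoxy-3-[3-(tert-butyldimethylsilyloxy)-3-methylbutyl]phenyl}ethanol | COc1cc(CCO)c(OCc2ccccc2)c(CCC(C)(C)O[Si](C)(C)C(C)(C)C)c1OCc1ccccc1 | intermediate
21 | {2,4-bis(benzyloxy)-5-methoxy-3-[3-(tert-butyldimethylsilyloxy)-3-methylbutyl]phenyl}acetaldehyde | COc1cc(CC=O)c(OCc2ccccc2)c(CCC(C)(C)O[Si](C)(C)C(C)(C)C)c1OCc1ccccc1 | intermediate (not isolated)
22 | {2,4-bis(benzyloxy)-5-methoxy-3-[3-(tert-butyldimethylsilyloxy)-3-methylbutyl]phenyl}acetic acid | COc1cc(CC(=O)O)c(OCc2ccccc2)c(CCC(C)(C)O[Si](C)(C)C(C)(C)C)c1OCc1ccccc1 | intermediate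
23 | 2-{2,4-bis(benzyloxy)-5-methoxy-3-[3-(tert-butyldimethylsilyloxy)-3-methylbutyl]phenyl}-1-(imidazol-1-yl)ethanone | COc1cc(CC(=O)n2ccnc2)c(OCc2ccccc2)c(CCC(C)(C)O[Si](C)(C)C(C)(C)C)c1OCc1ccccc1 | intermediate (not isolated)
24 | 2-{2,4-bis(benzyloxy)-5-methoxy-3-[3-(tert-butyldimethylsilyloxy)-3-methylbutyl]phenyl}-N-methoxy-N-methylacetamide | COc1cc(CC(=O)N(C)OC)c(OCc2ccccc2)c(CCC(C)(C)O[Si](C)(C)C(C)(C)C)c1OCc1ccccc1 | intermediate
25 | phloroglucinol | Oc1cc(O)cc(O)c1 | starting material
26 | 1,3,5-tris(methoxymethoxy)benzene | COCOc1cc(OCOC)cc(OCOC)c1 | intermediate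
27 | [2,4,6-tris(methoxymethoxy)phenyl]lithium | [Li]c1c(OCOC)cc(OCOC)cc1OCOC | intermediate (not isolated)
28 | lithium salt of the (±)-N-methoxy-N-methyl hemiaminal from 24 and 27 | [Li]OC(Cc1cc(OC)c(OCc2ccccc2)c(CCC(C)(C)O[Si](C)(C)C(C)(C)C)c1OCc1ccccc1)(N(C)OC)c1c(OCOC)cc(OCOC)cc1OCOC | intermediate (not isolated)
29 | 2-{2,4-bis(benzyloxy)-5-methoxy-3-[3-(tert-butyldimethylsilyloxy)-3-methylbutyl]phenyl}-1-[2,4,6-tris(methoxymethoxy)phenyl]ethanone | COCOc1cc(OCOC)c(C(=O)Cc2cc(OC)c(OCc3ccccc3)c(CCC(C)(C)O[Si](C)(C)C(C)(C)C)c2OCc2ccccc2)c(OCOC)c1 | intermediate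
30 | (E)-2-{2,4-bis(benzyloxy)-5-methoxy-3-[3-(tert-butyldimethylsilyloxy)-3-methylbutyl]phenyl}-3-(dimethylamino)-1-[2,4,6-tris(methoxymethoxy)phenyl]prop-2-en-1-one | CN(C)/C=C(\c1cc(OC)c(OCc2ccccc2)c(CCC(C)(C)O[Si](C)(C)C(C)(C)C)c1OCc1ccccc1)C(=O)c1c(OCOC)cc(OCOC)cc1OCOC | intermediate
31 | 2',4'-bis(benzyloxy)-5,7-dihydroxy-5'-methoxy-3'-[3-(tert-butyldimethylsilyloxy)-3-methylbutyl]isoflavone | COc1cc(-c2coc3cc(O)cc(O)c3c2=O)c(OCc2ccccc2)c(CCC(C)(C)O[Si](C)(C)C(C)(C)C)c1OCc1ccccc1 | intermediate (not isolated)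
32 | 2',4'-bis(benzyloxy)-5,7-dihydroxy-3'-(3-hydroxy-3-methylbutyl)-5'-methoxyisoflavone | COc1cc(-c2coc3cc(O)cc(O)c3c2=O)c(OCc2ccccc2)c(CCC(C)(C)O)c1OCc1ccccc1 | intermediate
33 | 2',4',5,7-tetrahydroxy-3'-(3-hydroxy-3-methylbutyl)-5'-methoxyisoflavone (CNP0277410.0) | COc1cc(-c2coc3cc(O)cc(O)c3c2=O)c(O)c(CCC(C)(C)O)c1O | target

**Step count**

Total steps: 17. Longest linear sequence: 13 (steps 1, 2, 4, 7, 8, 9, 10, 11, 12, 14, 15, 16, 17).

**Steps most likely to fail**

Step 7. The hindered tertiary lithium alkoxide may be methylated only in part at low temperature, and on warming the unmethylated alkoxide can undergo anion-accelerated ring opening. The fallback separates the two events. It sets out from dione 8 and alkenyllithium 13: the addition is quenched at −78 °C with aqueous NH4Cl and the racemic 3-benzyloxy-4-[(E)-4-(tert-butyldimethylsilyloxy)but-1-enyl]-4-hydroxy-2-[3-(tert-butyldimethylsilyloxy)-3-methylbutyl]cyclobut-2-enone F1 is isolated cold. The neutral carbinol is then methylated with MeI, Ag2O and K2CO3 in MeCN at room temperature, a known way to cap 4-hydroxycyclobutenones, and the route is rejoined at 15.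

Step 8. Ring opening of the methyl ether may be slow at 110 °C, and the dienylketene may be lost to dimerisation or to adventitious nucleophiles before it cyclises. The fallback runs the ring expansion on the free carbinol and differentiates the two oxygens afterwards. It sets out from 8 and 13 through the 4-hydroxycyclobutenone F1 described above. Heating F1 in degassed toluene at 80–110 °C, where 4-hydroxy compounds are known to expand more readily, should give 3-benzyloxy-6-[2-(tert-butyldimethylsilyloxy)ethyl]-2-[3-(tert-butyldimethylsilyloxy)-3-methylbutyl]benzene-1,4-diol F2. Under argon, one equivalent of MeI with K2CO3 in acetone should methylate the accessible C5' hydroxyl (next to a ring hydrogen and the benzyloxy group) in preference to the C2' hydroxyl, which is buried between two alkyl arms. The route is rejoined at 18.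

Step 14. The hindered, basic aryllithium may deprotonate the benzylic α-methylene of the amide instead of attacking its carbonyl, returning starting amide. The fallback uses a less basic nucleophile and a more reactive electrophile. It sets out from alcohol 20, which is oxidised with Dess–Martin periodinane (NaHCO3, CH2Cl2) to aldehyde 21, now isolated and used at once. Aryllithium 27 is transmetalated with anhydrous CeCl3 in THF at −78 °C to dichloro[2,4,6-tris(methoxymethoxy)phenyl]cerium F3. Addition of F3 to 21 should give racemic 2-{2,4-bis(benzyloxy)-5-methoxy-3-[3-(tert-butyldimethylsilyloxy)-3-methylbutyl]phenyl}-1-[2,4,6-tris(methoxymethoxy)phenyl]ethanol F4. A second Dess–Martin oxidation returns to the route at ketone 29.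

**Further compounds**

F1 | step 7 | (±)-3-benzyloxy-4-[(E)-4-(tert-butyldimethylsilyloxy)but-1-enyl]-4-hydroxy-2-[3-(tert-butyldimethylsilyloxy)-3-methylbutyl]cyclobut-2-enone | OC1(/C=C/CCO[Si](C)(C)C(C)(C)C)C(=O)C(CCC(C)(C)O[Si](C)(C)C(C)(C)C)=C1OCc1ccccc1
F2 | step 8 | 3-benzyloxy-6-[2-(tert-butyldimethylsilyloxy)ethyl]-2-[3-(tert-butyldimethylsilyloxy)-3-methylbutyl]benzene-1,4-diol | Oc1cc(CCO[Si](C)(C)C(C)(C)C)c(O)c(CCC(C)(C)O[Si](C)(C)C(C)(C)C)c1OCc1ccccc1
F3 | step 14 | dichloro[2,4,6-tris(methoxymethoxy)phenyl]cerium | Cl[Ce](Cl)c1c(OCOC)cc(OCOC)cc1OCOC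
F4 | step 14 | (±)-2-{2,4-bis(benzyloxy)-5-methoxy-3-[3-(tert-butyldimethylsilyloxy)-3-methylbutyl]phenyl}-1-[2,4,6-tris(methoxymethoxy)phenyl]ethanol | COCOc1cc(OCOC)c(C(O)Cc2cc(OC)c(OCc3ccccc3)c(CCC(C)(C)O[Si](C)(C)C(C)(C)C)c2OCc2ccccc2)c(OCOC)c1
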